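**Plan**

- Retrosynthesis cuts, in this order: the aryl O–Si bond; the C5–CH2 bond of the hydroxyisobutyl arm; the C6–C7 bond of ring B (the cyclohexenone); the C4–C5 bond (carbonyl to alkyne); the aryl–CH2 bond of the side chain; and the C2–C3 bond of a bicyclo[3.3.0]octanone that masks the C3a aldehyde and the C7a acetic acid arm.
- Enabling feature: C7 is a methylene between the quaternary ring-fusion carbon C7a and the enone β-carbon C6, and the carbonyl C4 sits on the other ring-fusion carbon C3a. A primary radical on a CH2 at C7a (acetic acid arm minus CO2) can therefore add to C6 of an ynone C4(=O)–C5≡C6.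
- Forward: ring A (the cyclopentane) is carried intact from cis-1,5-dimethylbicyclo[3.3.0]octane-3,7-dione. The aryl enyne chain is built separately (carboalumination, arylcopper allylation) and joined by acetylide addition. Ring B then closes in the radical step; the C5 arm and the free phenol come last.
- Stereochemistry: the cis relation of C3a and C7a comes from the meso dione; the absolute configuration (3aR,7aR) comes from enantiotopic deprotonation of the meso monoketone by a chiral lithium amide; the E-alkene comes from syn-carboalumination.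

Key step: step 16

The enantiomer of bis(1-phenylethyl)amine in step 3 is chosen so that its lithium amide deprotonates the methylene next to the bridgehead that becomes C3a, giving enol ether 6.

Abbreviation used in names: TIPS = triisopropylsilyl.

**Route**

Step 1
Reactants: 1 cis-1,5-dimethylbicyclo[3.3.0]octane-3,7-dione
Product: 2 cis-1,5-dimethylbicyclo[3.3.0]octane-3,7-dione mono(2,2-dimethylpropane-1,3-diyl) ketal
Conditions: 2,2-dimethylpropane-1,3-diol (1.0 equiv), p-TsOH·H2O (cat.), benzene, reflux, Dean–Stark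
Reagents that add atoms: 2,2-dimethylpropane-1,3-diol, OCC(C)(C)CO
Why: Acid-catalysed ketalisation with azeotropic removal of water; the two carbonyl groups are equivalent, so one equivalent of diol should give mainly the achiral monoketal (dione and bisketal are recycled).

Step 2
Reactants: 2 cis-1,5-dimethylbicyclo[3.3.0]octane-3,7-dione mono(2,2-dimethylpropane-1,3-diyl) ketal
Product: 5 cis-1,5-dimethylbicyclo[3.3.0]octan-3-one, via hydrazone 3 (not isolated), via deoxygenated ketal 4 (not isolated)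
Conditions: N2H4·H2O, KOH, diethylene glycol, 130 then 200 °C; then 2 M HCl, THF/H2O, rt
Reagents that add atoms: none
Why: Wolff–Kishner reduction of the free ketone through its hydrazone, the ketal being stable to hot base, followed by acid hydrolysis of the ketal to the meso monoketone.

Step 3
Reactants: 5 cis-1,5-dimethylbicyclo[3.3.0]octan-3-one
Product: 6 (1S,5R)-1,5-dimethyl-3-(trimethylsilyloxy)bicyclo[3.3.0]oct-2-ene
Conditions: C2-symmetric bis(1-phenylethyl)amine (antipode that gives 6), n-BuLi, LiCl, THF, –78 °C; TMSCl then 5, –100 °C (in situ quench)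
Reagents that add atoms: chlorotrimethylsilane, C[Si](C)(C)Cl
Why: Enantiotopic-group-selective deprotonation of a meso ketone by a C2-symmetric chiral lithium amide with in situ silylation, well established for cis-bicyclo[3.3.0]octan-3-ones; the choice of α-methylene fixes the absolute configuration of both quaternary carbons for the rest of the route.

Step 4
Reactants: 6 (1S,5R)-1,5-dimethyl-3-(trimethylsilyloxy)bicyclo[3.3.0]oct-2-ene
Product: 8 2-[(1R,2R)-2-formyl-1,2-dimethylcyclopentyl]acetic acid, via methoxy hydroperoxide 7 (not isolated)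
Conditions: O3, CH2Cl2/MeOH, –78 °C; then Me2S, –78 °C to rt
Reagents that add atoms: ozone, [O-][O+]=O
Why: Ozonolysis of the silyl enol ether cleaves C2–C3 to an aldehyde on one side and a silyl ester (hence the acid) on the other; the aldehyde sits on a quaternary carbon and cannot epimerise.

Step 5
Reactants: 8 2-[(1R,2R)-2-formyl-1,2-dimethylcyclopentyl]acetic acid
Product: 9 tert-butyl 2-[(1R,2R)-2-formyl-1,2-dimethylcyclopentyl]acetate
Conditions: O-tert-butyl-N,N'-diisopropylisourea, CH2Cl2, rt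
Reagents that add atoms: O-tert-butyl-N,N'-diisopropylisourea, CC(C)N=C(NC(C)C)OC(C)(C)C
Why: Neutral tert-butyl transfer from the isourea to the carboxylic acid leaves the aldehyde alone, and the bulky ester is chosen so that the alkoxide formed in step 13 cannot lactonise onto it.

Step 6
Reactants: 10 4-methoxy-2-methylphenol
Product: 11 2-bromo-4-methoxy-6-methylphenol
Conditions: NBS, CH2Cl2, 0 °C
Reagents that add atoms: N-bromosuccinimide, BrN1C(=O)CCC1=O
Why: Electrophilic aromatic bromination; the free hydroxyl is the strongest director and its para position is blocked, so bromine should enter the open ortho position.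

Step 7
Reactants: 11 2-bromo-4-methoxy-6-methylphenol
Product: 12 (2-bromo-4-methoxy-6-methylphenoxy)triisopropylsilane
Conditions: TIPSOTf, 2,6-lutidine, CH2Cl2, 0 °C to rt
Reagents that add atoms: triisopropylsilyl trifluoromethanesulfonate, CC(C)[Si](OS(=O)(=O)C(F)(F)F)(C(C)C)C(C)C
Why: Silylation of a hindered phenol with the silyl triflate; the bulky silyl ether is chosen because it resists O-to-C silyl migration in the ortho-metalated arene, tolerates mild base and acid, and is cleaved by fluoride at the end.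

Step 8
Reactants: 13 ethynyltrimethylsilane; 14 3-bromoprop-1-yne
Product: 16 trimethyl(penta-1,4-diyn-1-yl)silane, via alkynylmagnesium bromide 15 (not isolated)
Conditions: EtMgBr, THF, 0 °C to rt; then CuCl (cat.), 14, 50 °C
Reagents that add atoms: none
Why: Copper-catalysed coupling of an alkynyl Grignard reagent with a propargylic bromide, a standard route to skipped diynes, with the silyl group blocking one terminus.

Step 9
Reactants: 16 trimethyl(penta-1,4-diyn-1-yl)silane
Product: 19 (2E)-3-methyl-6-(trimethylsilyl)hex-2-en-5-yn-1-ol, via alkenylalane 17 (not isolated), via lithium alkenylalanate 18 (not isolated)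
Conditions: Me3Al, Cp2ZrCl2 (cat.), CH2Cl2, 0 °C to rt; evaporate; n-BuLi, THF, –78 °C; (CH2O)n, to rt; aq. HCl
Reagents that add atoms: trimethylaluminium, C[Al](C)C; paraformaldehyde (formaldehyde unit), C=O
Why: Zirconium-catalysed syn-carboalumination (Negishi) places methyl on the internal and aluminium on the terminal carbon of the free alkyne, the silylated alkyne being much less reactive, and hydroxymethylation of the alanate with retention gives the E-allylic alcohol.

Step 10
Reactants: 19 (2E)-3-methyl-6-(trimethylsilyl)hex-2-en-5-yn-1-ol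
Product: 20 [(4E)-6-bromo-4-methylhex-4-en-1-yn-1-yl]trimethylsilane
Conditions: CBr4, PPh3, CH2Cl2, 0 °C
Reagents that add atoms: carbon tetrabromide, BrC(Br)(Br)Br
Why: Appel bromination of a primary allylic alcohol proceeds by SN2 displacement without allylic transposition or loss of alkene geometry.

Step 11
Reactants: 12 (2-bromo-4-methoxy-6-methylphenoxy)triisopropylsilane; 20 [(4E)-6-bromo-4-methylhex-4-en-1-yn-1-yl]trimethylsilane
Product: 23 triisopropyl{4-methoxy-2-methyl-6-[(2E)-3-methyl-6-(trimethylsilyl)hex-2-en-5-yn-1-yl]phenoxy}silane, via aryllithium 21 (not isolated), via arylcopper 22 (not isolated)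
Conditions: t-BuLi (2 equiv), Et2O, –78 °C; CuBr·SMe2, –78 to –40 °C; then 20, –78 to 0 °C
Reagents that add atoms: none
Why: Bromine–lithium exchange, transmetalation to copper and SN2 allylation by the primary allylic bromide is the usual way of prenylating arenes; attack at the fully substituted γ-carbon is disfavoured and the E-geometry is retained.

Step 12
Reactants: 23 triisopropyl{4-methoxy-2-methyl-6-[(2E)-3-methyl-6-(trimethylsilyl)hex-2-en-5-yn-1-yl]phenoxy}silane
Product: 24 triisopropyl{4-methoxy-2-methyl-6-[(2E)-3-methylhex-2-en-5-yn-1-yl]phenoxy}silane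
Conditions: K2CO3, MeOH/THF, 0 °C
Reagents that add atoms: none
Why: Base-catalysed methanolysis of the alkynyl C–Si bond is fast, while the hindered aryl triisopropylsilyl ether should survive brief exposure at 0 °C.

Step 13
Reactants: 24 triisopropyl{4-methoxy-2-methyl-6-[(2E)-3-methylhex-2-en-5-yn-1-yl]phenoxy}silane; 9 tert-butyl 2-[(1R,2R)-2-formyl-1,2-dimethylcyclopentyl]acetate
Product: 26 tert-butyl 2-[(1R,2R)-2-{(1RS,5E)-1-hydroxy-7-[5-methoxy-3-methyl-2-(TIPS-oxy)phenyl]-5-methylhept-5-en-2-yn-1-yl}-1,2-dimethylcyclopentyl]acetate, via lithium acetylide 25 (not isolated)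
Conditions: n-BuLi, THF, –78 °C; then 9, –78 °C; AcOH quench at –78 °C
Reagents that add atoms: none
Why: 1,2-Addition of a lithium acetylide to a non-enolisable neopentyl aldehyde at low temperature; the carbinol centre forms as a mixture that does not matter because it is oxidised in the next step.

Step 14
Reactants: 26 tert-butyl 2-[(1R,2R)-2-{(1RS,5E)-1-hydroxy-7-[5-methoxy-3-methyl-2-(TIPS-oxy)phenyl]-5-methylhept-5-en-2-yn-1-yl}-1,2-dimethylcyclopentyl]acetate
Product: 27 tert-butyl 2-[(1R,2R)-2-{(5E)-7-[5-methoxy-3-methyl-2-(TIPS-oxy)phenyl]-5-methylhept-5-en-2-ynoyl}-1,2-dimethylcyclopentyl]acetate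
Conditions: Dess–Martin periodinane, NaHCO3, CH2Cl2, 0 °C to rt
Reagents that add atoms: none
Why: Dess–Martin oxidation of a secondary propargylic alcohol under buffered, non-basic conditions avoids isomerisation of the skipped enyne next to the new ynone.

Step 15
Reactants: 27 tert-butyl 2-[(1R,2R)-2-{(5E)-7-[5-methoxy-3-methyl-2-(TIPS-oxy)phenyl]-5-methylhept-5-en-2-ynoyl}-1,2-dimethylcyclopentyl]acetate
Product: 29 1,3-dioxoisoindolin-2-yl 2-[(1R,2R)-2-{(5E)-7-[5-methoxy-3-methyl-2-(TIPS-oxy)phenyl]-5-methylhept-5-en-2-ynoyl}-1,2-dimethylcyclopentyl]acetate, via ynone acid 28 (not isolated)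
Conditions: TFA/CH2Cl2 (1:4), 0 °C; evaporate with toluene; then N-hydroxyphthalimide, N,N'-diisopropylcarbodiimide, DMAP (cat.), CH2Cl2, 0 °C to rt
Reagents that add atoms: N-hydroxyphthalimide, ON1C(=O)c2ccccc2C1=O
Why: Acidolysis of the tert-butyl ester with loss of isobutene, to which ynone, alkene and aryl silyl ether should be stable at 0 °C, followed by carbodiimide (Steglich-type) esterification of the crude acid so that the sensitive ynone acid is not stored.

Step 16
Reactants: 29 1,3-dioxoisoindolin-2-yl 2-[(1R,2R)-2-{(5E)-7-[5-methoxy-3-methyl-2-(TIPS-oxy)phenyl]-5-methylhept-5-en-2-ynoyl}-1,2-dimethylcyclopentyl]acetate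
Product: 30 (3aR,7aR)-6-{(2E)-4-[5-methoxy-3-methyl-2-(TIPS-oxy)phenyl]-2-methylbut-2-en-1-yl}-3a,7a-dimethyl-1,2,3,3a,7,7a-hexahydro-4H-inden-4-one
Conditions: undivided cell, Zn anode, reticulated vitreous carbon cathode, constant current (about 2.2 F/mol), n-Bu4NPF6 (0.1 M), (CF3)2CHOH (3 equiv), DMF, 5 mM, rt
Reagents that add atoms: none
Why: Proposed new method: one-electron reduction of the N-acyloxyphthalimide at the cathode (assisted by Zn2+ from the anode and the fluoro alcohol) releases CO2 and phthalimide anion and leaves a primary radical on the CH2 attached to the future C7a; this radical adds to the ynone β-carbon, and the resulting α-keto vinyl radical is reduced and protonated at C5 to give the enone. The closest known reaction type is the cathodic decarboxylative Giese addition of N-acyloxyphthalimides to electron-poor alkenes, extended here to an intramolecular addition to an alkynyl ketone. Ring B closes in the 6-endo-dig mode; no stereocentre is formed and the two quaternary centres are untouched. The step needs 6-endo rather than 5-exo closure and electron transfer to the ester rather than to the ynone. The nucleophilic alkyl radical is polarity-matched with the β-carbon, attack at the α-carbon would give an unstabilised vinyl radical in a strained five-membered ring, the two cis quaternary carbons hold the chain ends together, and the ester is expected to be reduced several hundred millivolts before a dialkyl ynone. High dilution and a mild proton donor are meant to suppress intermolecular addition and base-induced isomerisation of the skipped enyne.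

Step 17
Reactants: 30 (3aR,7aR)-6-{(2E)-4-[5-methoxy-3-methyl-2-(TIPS-oxy)phenyl]-2-methylbut-2-en-1-yl}-3a,7a-dimethyl-1,2,3,3a,7,7a-hexahydro-4H-inden-4-one
Product: 31 (3aR,7aR)-5-iodo-6-{(2E)-4-[5-methoxy-3-methyl-2-(TIPS-oxy)phenyl]-2-methylbut-2-en-1-yl}-3a,7a-dimethyl-1,2,3,3a,7,7a-hexahydro-4H-inden-4-one
Conditions: I2, pyridine/CH2Cl2, DMAP (cat.), rt, dark
Reagents that add atoms: iodine, II
Why: α-Iodination of the enone by the amine-mediated addition–iodination–elimination sequence; molecular iodine without an oxidant should spare the electron-rich arene and the isolated alkene.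

Step 18
Reactants: 32 3-hydroxy-3-methylbutanoic acid
Product: 33 1,3-dioxoisoindolin-2-yl 3-hydroxy-3-methylbutanoate
Conditions: N-hydroxyphthalimide, N,N'-diisopropylcarbodiimide, DMAP (cat.), CH2Cl2, 0 °C to rt
Reagents that add atoms: N-hydroxyphthalimide, ON1C(=O)c2ccccc2C1=O
Why: Carbodiimide esterification of the acid; the tertiary hydroxyl is too hindered to be acylated and needs no protection.

Step 19
Reactants: 31 (3aR,7aR)-5-iodo-6-{(2E)-4-[5-methoxy-3-methyl-2-(TIPS-oxy)phenyl]-2-methylbut-2-en-1-yl}-3a,7a-dimethyl-1,2,3,3a,7,7a-hexahydro-4H-inden-4-one; 33 1,3-dioxoisoindolin-2-yl 3-hydroxy-3-methylbutanoate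
Product: 34 (3aR,7aR)-5-(2-hydroxy-2-methylpropyl)-6-{(2E)-4-[5-methoxy-3-methyl-2-(TIPS-oxy)phenyl]-2-methylbut-2-en-1-yl}-3a,7a-dimethyl-1,2,3,3a,7,7a-hexahydro-4H-inden-4-one
Conditions: NiCl2(glyme) (20 mol%), 4,4'-di-tert-butyl-2,2'-bipyridine (20 mol%), Zn dust (3 equiv), DMA, rt
Reagents that add atoms: none
Why: Nickel-catalysed reductive cross-electrophile coupling of an alkenyl iodide with a redox-active ester: oxidative addition of low-valent nickel to the C–I bond, capture of the 2-hydroxy-2-methylpropyl radical released from 33 with loss of CO2, and reductive elimination, with zinc closing the cycle.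

Step 20
Reactants: 34 (3aR,7aR)-5-(2-hydroxy-2-methylpropyl)-6-{(2E)-4-[5-methoxy-3-methyl-2-(TIPS-oxy)phenyl]-2-methylbut-2-en-1-yl}-3a,7a-dimethyl-1,2,3,3a,7,7a-hexahydro-4H-inden-4-one
Product: 35 (3aR,7aR)-5-(2-hydroxy-2-methylpropyl)-6-[(2E)-4-(2-hydroxy-5-methoxy-3-methylphenyl)-2-methylbut-2-en-1-yl]-3a,7a-dimethyl-1,2,3,3a,7,7a-hexahydro-4H-inden-4-one
Conditions: TBAF, AcOH, THF, 0 °C
Reagents that add atoms: none
Why: Fluoride cleavage of the aryl silyl ether, buffered with acetic acid so that the phenoxide does not isomerise the skipped dienone, leaves tertiary alcohol, enone and alkene untouched.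

**Compound list**

1 | cis-1,5-dimethylbicyclo[3.3.0]octane-3,7-dione (meso) | O=C1C[C@]2(C)CC(=O)C[C@]2(C)C1 | starting material
2 | cis-1,5-dimethylbicyclo[3.3.0]octane-3,7-dione mono(2,2-dimethylpropane-1,3-diyl) ketal (achiral) | O=C1C[C@]2(C)CC3(C[C@]2(C)C1)OCC(C)(C)CO3 | intermediate
3 | hydrazone of 2 at the free carbonyl | NN=C1C[C@]2(C)CC3(C[C@]2(C)C1)OCC(C)(C)CO3 | intermediate
4 | cis-1,5-dimethylbicyclo[3.3.0]octan-3-one 2,2-dimethylpropane-1,3-diyl ketal | C1C[C@]2(C)CC3(C[C@]2(C)C1)OCC(C)(C)CO3 | intermediate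
5 | cis-1,5-dimethylbicyclo[3.3.0]octan-3-one (meso) | O=C1C[C@]2(C)CCC[C@]2(C)C1 | intermediate
6 | (1S,5R)-1,5-dimethyl-3-(trimethylsilyloxy)bicyclo[3.3.0]oct-2-ene | C[Si](C)(C)OC1=C[C@]2(C)CCC[C@]2(C)C1 | intermediate
7 | trimethylsilyl 2-[(1R,2R)-2-[hydroperoxy(methoxy)methyl]-1,2-dimethylcyclopentyl]acetate (epimers at the peroxy carbon) | COC(OO)[C@]1(C)CCC[C@]1(C)CC(=O)O[Si](C)(C)C | intermediate
8 | 2-[(1R,2R)-2-formyl-1,2-dimethylcyclopentyl]acetic acid | O=C[C@]1(C)CCC[C@]1(C)CC(=O)O | intermediate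
9 | tert-butyl 2-[(1R,2R)-2-formyl-1,2-dimethylcyclopentyl]acetate | O=C[C@]1(C)CCC[C@]1(C)CC(=O)OC(C)(C)C | intermediate
10 | 4-methoxy-2-methylphenol | COc1ccc(O)c(C)c1 | starting material
11 | 2-bromo-4-methoxy-6-methylphenol | COc1cc(C)c(O)c(Br)c1 | intermediate
12 | (2-bromo-4-methoxy-6-methylphenoxy)triisopropylsilane | COc1cc(C)c(O[Si](C(C)C)(C(C)C)C(C)C)c(Br)c1 | intermediate
13 | ethynyltrimethylsilane | C#C[Si](C)(C)C | starting material
14 | 3-bromoprop-1-yne (propargyl bromide) | C#CCBr | starting material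
15 | [(trimethylsilyl)ethynyl]magnesium bromide | C[Si](C)(C)C#C[Mg]Br | intermediate
16 | trimethyl(penta-1,4-diyn-1-yl)silane | C#CCC#C[Si](C)(C)C | intermediate
17 | dimethyl[(1E)-2-methyl-5-(trimethylsilyl)pent-1-en-4-yn-1-yl]alane | C[Al](C)/C=C(\C)CC#C[Si](C)(C)C | intermediate
18 | lithium butyl(dimethyl)[(1E)-2-methyl-5-(trimethylsilyl)pent-1-en-4-yn-1-yl]alanate | [Li+].CCCC[Al-](C)(C)/C=C(\C)CC#C[Si](C)(C)C | intermediate
19 | (2E)-3-methyl-6-(trimethylsilyl)hex-2-en-5-yn-1-ol | OC/C=C(\C)CC#C[Si](C)(C)C | intermediate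
20 | [(4E)-6-bromo-4-methylhex-4-en-1-yn-1-yl]trimethylsilane | BrC/C=C(\C)CC#C[Si](C)(C)C | intermediate
21 | [5-methoxy-3-methyl-2-(triisopropylsilyloxy)phenyl]lithium | COc1cc(C)c(O[Si](C(C)C)(C(C)C)C(C)C)c([Li])c1 | intermediate
22 | [5-methoxy-3-methyl-2-(triisopropylsilyloxy)phenyl]copper | COc1cc(C)c(O[Si](C(C)C)(C(C)C)C(C)C)c([Cu])c1 | intermediate
23 | triisopropyl{4-methoxy-2-methyl-6-[(2E)-3-methyl-6-(trimethylsilyl)hex-2-en-5-yn-1-yl]phenoxy}silane | COc1cc(C)c(O[Si](C(C)C)(C(C)C)C(C)C)c(C/C=C(\C)CC#C[Si](C)(C)C)c1 | intermediate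
24 | triisopropyl{4-methoxy-2-methyl-6-[(2E)-3-methylhex-2-en-5-yn-1-yl]phenoxy}silane | COc1cc(C)c(O[Si](C(C)C)(C(C)C)C(C)C)c(C/C=C(\C)CC#C)c1 | intermediate
25 | {(4E)-6-[5-methoxy-3-methyl-2-(triisopropylsilyloxy)phenyl]-4-methylhex-4-en-1-yn-1-yl}lithium | COc1cc(C)c(O[Si](C(C)C)(C(C)C)C(C)C)c(C/C=C(\C)CC#C[Li])c1 | intermediate
26 | tert-butyl 2-[(1R,2R)-2-{(1RS,5E)-1-hydroxy-7-[5-methoxy-3-methyl-2-(triisopropylsilyloxy)phenyl]-5-methylhept-5-en-2-yn-1-yl}-1,2-dimethylcyclopentyl]acetate | COc1cc(C)c(O[Si](C(C)C)(C(C)C)C(C)C)c(C/C=C(\C)CC#CC(O)[C@]2(C)CCC[C@]2(C)CC(=O)OC(C)(C)C)c1 | intermediate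
27 | tert-butyl 2-[(1R,2R)-2-{(5E)-7-[5-methoxy-3-methyl-2-(triisopropylsilyloxy)phenyl]-5-methylhept-5-en-2-ynoyl}-1,2-dimethylcyclopentyl]acetate | COc1cc(C)c(O[Si](C(C)C)(C(C)C)C(C)C)c(C/C=C(\C)CC#CC(=O)[C@]2(C)CCC[C@]2(C)CC(=O)OC(C)(C)C)c1 | intermediate
28 | 2-[(1R,2R)-2-{(5E)-7-[5-methoxy-3-methyl-2-(triisopropylsilyloxy)phenyl]-5-methylhept-5-en-2-ynoyl}-1,2-dimethylcyclopentyl]acetic acid | COc1cc(C)c(O[Si](C(C)C)(C(C)C)C(C)C)c(C/C=C(\C)CC#CC(=O)[C@]2(C)CCC[C@]2(C)CC(=O)O)c1 | intermediate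
29 | 1,3-dioxoisoindolin-2-yl 2-[(1R,2R)-2-{(5E)-7-[5-methoxy-3-methyl-2-(triisopropylsilyloxy)phenyl]-5-methylhept-5-en-2-ynoyl}-1,2-dimethylcyclopentyl]acetate | COc1cc(C)c(O[Si](C(C)C)(C(C)C)C(C)C)c(C/C=C(\C)CC#CC(=O)[C@]2(C)CCC[C@]2(C)CC(=O)ON2C(=O)c3ccccc3C2=O)c1 | intermediate
30 | (3aR,7aR)-6-{(2E)-4-[5-methoxy-3-methyl-2-(triisopropylsilyloxy)phenyl]-2-methylbut-2-en-1-yl}-3a,7a-dimethyl-1,2,3,3a,7,7a-hexahydro-4H-inden-4-one | COc1cc(C)c(O[Si](C(C)C)(C(C)C)C(C)C)c(C/C=C(\C)CC2=CC(=O)[C@]3(C)CCC[C@]3(C)C2)c1 | intermediate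
31 | (3aR,7aR)-5-iodo-6-{(2E)-4-[5-methoxy-3-methyl-2-(triisopropylsilyloxy)phenyl]-2-methylbut-2-en-1-yl}-3a,7a-dimethyl-1,2,3,3a,7,7a-hexahydro-4H-inden-4-one | COc1cc(C)c(O[Si](C(C)C)(C(C)C)C(C)C)c(C/C=C(\C)CC2=C(I)C(=O)[C@]3(C)CCC[C@]3(C)C2)c1 | intermediate
32 | 3-hydroxy-3-methylbutanoic acid | CC(C)(O)CC(=O)O | starting material
33 | 1,3-dioxoisoindolin-2-yl 3-hydroxy-3-methylbutanoate | CC(C)(O)CC(=O)ON1C(=O)c2ccccc2C1=O | intermediate
34 | (3aR,7aR)-5-(2-hydroxy-2-methylpropyl)-6-{(2E)-4-[5-methoxy-3-methyl-2-(triisopropylsilyloxy)phenyl]-2-methylbut-2-en-1-yl}-3a,7a-dimethyl-1,2,3,3a,7,7a-hexahydro-4H-inden-4-one | COc1cc(C)c(O[Si](C(C)C)(C(C)C)C(C)C)c(C/C=C(\C)CC2=C(CC(C)(C)O)C(=O)[C@]3(C)CCC[C@]3(C)C2)c1 | intermediate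
35 | (3aR,7aR)-5-(2-hydroxy-2-methylpropyl)-6-[(2E)-4-(2-hydroxy-5-methoxy-3-methylphenyl)-2-methylbut-2-en-1-yl]-3a,7a-dimethyl-1,2,3,3a,7,7a-hexahydro-4H-inden-4-one (CNP0158008.2) | COc1cc(C)c(O)c(C/C=C(\C)CC2=C(CC(C)(C)O)C(=O)[C@]3(C)CCC[C@]3(C)C2)c1 | target

**Count and risks**

Total step count: 20. Longest linear sequence: 12 steps (1, 2, 3, 4, 5, 13, 14, 15, 16, 17, 19, 20; the branch from 13 and 14 through steps 8–12 is equally long).

Steps most likely to fail:

1. Step 16 (proposed new method). Electron transfer may go to the ynone instead of the ester; the primary radical may be quenched before it reaches C6; the vinyl radical may take a hydrogen from the allylic methyl group by a 1,5-shift and scramble the side-chain alkene; phthalimide anion may isomerise the skipped enyne. The fallback closes ring B by a tin hydride chain reaction of an alkyl iodide, a known way of cyclising iodoalkyl ynones in the endo mode. It sets out from acid 8 and uses acetylide 25. Acid 8 is converted with N-hydroxypyridine-2-thione and N,N'-dicyclohexylcarbodiimide in the dark into the Barton ester 2-thioxopyridin-1(2H)-yl 2-[(1R,2R)-2-formyl-1,2-dimethylcyclopentyl]acetate F1. Irradiation of F1 with iodoform gives (1R,2S)-2-(iodomethyl)-1,2-dimethylcyclopentane-1-carbaldehyde F2. Acetylide 25 adds to the aldehyde at –78 °C to give the propargylic alcohol (5E)-1-[(1R,2S)-2-(iodomethyl)-1,2-dimethylcyclopentyl]-7-[5-methoxy-3-methyl-2-(triisopropylsilyloxy)phenyl]-5-methylhept-5-en-2-yn-1-ol F3. Dess–Martin oxidation gives the iodo ynone (5E)-1-[(1R,2S)-2-(iodomethyl)-1,2-dimethylcyclopentyl]-7-[5-methoxy-3-methyl-2-(triisopropylsilyloxy)phenyl]-5-methylhept-5-en-2-yn-1-one F4. Slow addition of Bu3SnH and AIBN in benzene at 80 °C should then give the enone, and the route is rejoined at 30.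

2. Step 19. Reductive loss of iodine from the α-iodoenone may outrun cross-coupling, reductive elimination at the tetrasubstituted alkene carbon may be slow, and the alkyl radical may dimerise or be reduced. The fallback sets out from 31 and builds the arm in two polar operations. Stille coupling with tributyl(2-methylallyl)stannane (Pd2(dba)3, AsPh3, CuI, DMF) gives the methallyl enone (3aR,7aR)-6-{(2E)-4-[5-methoxy-3-methyl-2-(triisopropylsilyloxy)phenyl]-2-methylbut-2-en-1-yl}-3a,7a-dimethyl-5-(2-methylprop-2-en-1-yl)-1,2,3,3a,7,7a-hexahydro-4H-inden-4-one F5. Oxymercuration with Hg(OAc)2 in THF/H2O, which is faster at the 1,1-disubstituted than at the trisubstituted alkene, gives the organomercurial (3aR,7aR)-5-[3-(acetoxymercurio)-2-hydroxy-2-methylpropyl]-6-{(2E)-4-[5-methoxy-3-methyl-2-(triisopropylsilyloxy)phenyl]-2-methylbut-2-en-1-yl}-3a,7a-dimethyl-1,2,3,3a,7,7a-hexahydro-4H-inden-4-one F6. Reduction in the same flask with NaBH4/NaOH at 0 °C rejoins the route at 34.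

3. Step 3. Discrimination between the two enantiotopic, neopentyl-type methylenes may be insufficient, giving material of low enantiomeric purity. The fallback sets out from 5 and replaces asymmetric deprotonation by resolution. LiN(i-Pr)2 and TMSCl give the racemic silyl enol ether rac-1,5-dimethyl-3-(trimethylsilyloxy)bicyclo[3.3.0]oct-2-ene F7. Ozonolysis as in step 4 passes through the racemic methoxy hydroperoxide trimethylsilyl rac-2-[2-[hydroperoxy(methoxy)methyl]-1,2-dimethylcyclopentyl]acetate F8 to the racemic aldehyde acid rac-2-(cis-2-formyl-1,2-dimethylcyclopentyl)acetic acid F9. Esterification as in step 5 gives the racemic ester tert-butyl rac-2-(cis-2-formyl-1,2-dimethylcyclopentyl)acetate F10. Preparative chromatography on a chiral stationary phase separates the enantiomers, and the (1R,2R)-enantiomer rejoins the route at 9.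

**Further compounds**

F1 | step 16 | 2-thioxopyridin-1(2H)-yl 2-[(1R,2R)-2-formyl-1,2-dimethylcyclopentyl]acetate | O=C[C@]1(C)CCC[C@]1(C)CC(=O)On1ccccc1=S
F2 | step 16 | (1R,2S)-2-(iodomethyl)-1,2-dimethylcyclopentane-1-carbaldehyde | O=C[C@]1(C)CCC[C@]1(C)CI
F3 | step 16 | (5E)-1-[(1R,2S)-2-(iodomethyl)-1,2-dimethylcyclopentyl]-7-[5-methoxy-3-methyl-2-(triisopropylsilyloxy)phenyl]-5-methylhept-5-en-2-yn-1-ol (carbinol epimers) | COc1cc(C)c(O[Si](C(C)C)(C(C)C)C(C)C)c(C/C=C(\C)CC#CC(O)[C@]2(C)CCC[C@]2(C)CI)c1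
F4 | step 16 | (5E)-1-[(1R,2S)-2-(iodomethyl)-1,2-dimethylcyclopentyl]-7-[5-methoxy-3-methyl-2-(triisopropylsilyloxy)phenyl]-5-methylhept-5-en-2-yn-1-one | COc1cc(C)c(O[Si](C(C)C)(C(C)C)C(C)C)c(C/C=C(\C)CC#CC(=O)[C@]2(C)CCC[C@]2(C)CI)c1
F5 | step 19 | (3aR,7aR)-6-{(2E)-4-[5-methoxy-3-methyl-2-(triisopropylsilyloxy)phenyl]-2-methylbut-2-en-1-yl}-3a,7a-dimethyl-5-(2-methylprop-2-en-1-yl)-1,2,3,3a,7,7a-hexahydro-4H-inden-4-one | COc1cc(C)c(O[Si](C(C)C)(C(C)C)C(C)C)c(C/C=C(\C)CC2=C(CC(C)=C)C(=O)[C@]3(C)CCC[C@]3(C)C2)c1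
F6 | step 19 | (3aR,7aR)-5-[3-(acetoxymercurio)-2-hydroxy-2-methylpropyl]-6-{(2E)-4-[5-methoxy-3-methyl-2-(triisopropylsilyloxy)phenyl]-2-methylbut-2-en-1-yl}-3a,7a-dimethyl-1,2,3,3a,7,7a-hexahydro-4H-inden-4-one (carbinol epimers) | COc1cc(C)c(O[Si](C(C)C)(C(C)C)C(C)C)c(C/C=C(\C)CC2=C(CC(C)(O)C[Hg]OC(C)=O)C(=O)[C@]3(C)CCC[C@]3(C)C2)c1
F7 | step 3 | rac-1,5-dimethyl-3-(trimethylsilyloxy)bicyclo[3.3.0]oct-2-ene (both enantiomers) | C[Si](C)(C)OC1=C[C@]2(C)CCC[C@]2(C)C1.C[Si](C)(C)OC1=C[C@@]2(C)CCC[C@@]2(C)C1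
F8 | step 3 | trimethylsilyl rac-2-[2-[hydroperoxy(methoxy)methyl]-1,2-dimethylcyclopentyl]acetate (cis ring substituents; both enantiomers) | COC(OO)[C@]1(C)CCC[C@]1(C)CC(=O)O[Si](C)(C)C.COC(OO)[C@@]1(C)CCC[C@@]1(C)CC(=O)O[Si](C)(C)C
F9 | step 3 | rac-2-(cis-2-formyl-1,2-dimethylcyclopentyl)acetic acid (both enantiomers) | O=C[C@]1(C)CCC[C@]1(C)CC(=O)O.O=C[C@@]1(C)CCC[C@@]1(C)CC(=O)O
F10 | step 3 | tert-butyl rac-2-(cis-2-formyl-1,2-dimethylcyclopentyl)acetate (both enantiomers) | O=C[C@]1(C)CCC[C@]1(C)CC(=O)OC(C)(C)C.O=C[C@@]1(C)CCC[C@@]1(C)CC(=O)OC(C)(C)C
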